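The cyclopentanone of the trans-hydrindanone is taken apart at C1–C2, C2–C3 and the C3a–C7a fusion bond: an acyclic 1,7-enyne is folded by a cobalt-mediated (2+2+1) cyclocarbonylation that closes the six-membered ring B and the five-membered ring A together and creates only C3a. The step exploits the fact that the C2 carbonyl lies between C1 and C3, opposite the ring fusion, while the contiguous C4, C5 and C6 oxygens of ring B come from D-arabinose. The precursor carries the vinyl group next to a small axial C4 benzyl ether, a cis-acetonide on C5/C6, the C7 isopropenyl group and an alkyne capped by the silylated (S)-carbinol that becomes C1′.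

Key step: step 14

Remark: indane locants (C1–C7a, C1′ for the side-chain carbinol carbon) are used for the open-chain intermediates as well; the acyl groups are read from the target as (2R)-2-methylbutanoyl and (2E,4S)-4-acetoxy-3-methylpent-2-enoyl.

Step 1
Reactants: 1 D-arabinose
Product: 2 3,4-O-isopropylidene-D-arabinopyranose (anomeric mixture)
Conditions: Me2C(OMe)2, p-TsOH·H2O (cat.), DMF, rt
Reagents that add atoms: 2,2-dimethoxypropane, COC(C)(C)OC
Why: thermodynamic transketalisation should take the only cis-vicinal diol of the pyranose (O3/O4), which fixes the future C5/C6 cis-diol and leaves the lactol and O2 free; no stereocentre is created.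

Step 2
Reactants: 2 3,4-O-isopropylidene-D-arabinopyranose
Product: 3 1,2-dideoxy-4,5-O-isopropylidene-D-arabino-hex-1-enitol (vinyl diol)
Conditions: Ph3PCH3Br, KOt-Bu, THF, 0 °C → reflux
Reagents that add atoms: methyltriphenylphosphonium bromide, C[P+](c1ccccc1)(c1ccccc1)c1ccccc1.[Br-]
Why: Wittig methylenation of the open-chain aldehyde tautomer of the lactol (excess ylide covers the two hydroxyls) should give the C3=C3a vinyl group without touching the three sugar stereocentres.

Step 3
Reactants: 3 vinyl diol
Product: 4 6-O-(tert-butyldiphenylsilyl)-1,2-dideoxy-4,5-O-isopropylidene-D-arabino-hex-1-enitol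
Conditions: TBDPSCl, imidazole, CH2Cl2, 0 °C
Reagents that add atoms: tert-butyl(chloro)diphenylsilane, CC(C)(C)[Si](Cl)(c1ccccc1)c1ccccc1
Why: silylation with the bulky chlorosilane should be selective for the primary hydroxyl (future C7) over the secondary allylic one.

Step 4
Reactants: 4 primary silyl ether
Product: 5 3-O-benzyl-6-O-(tert-butyldiphenylsilyl)-1,2-dideoxy-4,5-O-isopropylidene-D-arabino-hex-1-enitol
Conditions: NaH, BnBr, Bu4NI (cat.), THF/DMF, 0 °C → rt
Reagents that add atoms: benzyl bromide, BrCc1ccccc1
Why: Williamson etherification of the secondary allylic alkoxide installs a small C4 ether that tolerates an axial position in the key step and is later removed reductively; the bulky silyl ether should not migrate under NaH.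

Step 5
Reactants: 5 benzyl silyl diether
Product: 6 3-O-benzyl-1,2-dideoxy-4,5-O-isopropylidene-D-arabino-hex-1-enitol (primary alcohol)
Conditions: TBAF, THF, rt
Reagents that add atoms: none
Why: fluoride cleaves the Si–O bond and frees the primary alcohol while benzyl ether and acetonide are inert.

Step 6
Reactants: 6 primary alcohol; 7 ethyl 2-(triphenylphosphoranylidene)propanoate
Product: 9 ethyl (E)-enoate C6–C7H=C(CH3)–CO2Et of the C4-benzyloxy C5/C6-acetonide vinyl chain (sugar stereocentres retained), via aldehyde 8 (not isolated)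
Conditions: Dess–Martin periodinane, CH2Cl2, 0 °C → rt; then 7 (excess), rt
Reagents that add atoms: none
Why: Dess–Martin oxidation followed in the same flask by Wittig olefination with the stabilised α-branched ylide traps the epimerisable α-alkoxy aldehyde at once and should give the E-trisubstituted enoate (ester trans to C6, methyl cis), the geometry that later enforces A(1,3) control.

Step 7
Reactants: 9 ethyl (E)-enoate
Product: 10 (E)-allylic alcohol C6–C7H=C(CH3)–CH2OH (other groups as in 9)
Conditions: i-Bu2AlH, CH2Cl2, −78 °C; aq. KNaC4H4O6 (potassium sodium tartrate)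
Reagents that add atoms: none
Why: 1,2-reduction of the enoate by the aluminium hydride gives the E-allylic alcohol needed for the sigmatropic step without touching the stereocentres.

Step 8
Reactants: 10 (E)-allylic alcohol; 11 triethyl orthoacetate
Product: 13 ethyl ester with C7 bearing isopropenyl and CH2CO2Et (isopropenyl and O6 syn along the C5–C6–C7–C7a zigzag), via ketene acetal 12 (not isolated)
Conditions: MeC(OEt)3 (excess), EtCO2H (cat.), 140 °C, EtOH distilled off
Reagents that add atoms: none
Why: Johnson–Claisen rearrangement through a chair in which C6–H eclipses the alkene (A(1,3) strain with the cis methyl) and the new C7–C7a bond forms anti to the C6–O bond, which should set C7 as required and deliver C7a and C1 as the acetate arm.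

Step 9
Reactants: 13 ethyl ester
Product: 14 aldehyde C7–CH2–CHO (C7 unchanged)
Conditions: i-Bu2AlH (1.1 equiv), toluene, −78 °C; MeOH, then aq. KNaC4H4O6
Reagents that add atoms: none
Why: partial reduction of the ester stops at the tetrahedral aluminium hemiacetal at −78 °C and gives the aldehyde whose CH2–CHO unit holds C7a and C1.

Step 10
Reactants: 14 aldehyde
Product: 16 terminal alkyne C7–C≡CH (a 3-isopropenyl-1-alkyne with the sugar-derived chain), via alkenyl nonaflate 15 (not isolated)
Conditions: n-C4F9SO2F, P2-Et phosphazene base (2.5 equiv), DMF, −20 °C → rt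
Reagents that add atoms: none
Why: one-pot enol nonaflation and E2 elimination of an enolisable aldehyde to the terminal alkyne (alkenyl nonaflate route); the neutral phosphazene base is too weak to deprotonate the doubly activated C7–H, so C7 should be kept and no allene should form.

Step 11
Reactants: 16 terminal alkyne; 17 N-methoxy-N-methylacetamide
Product: 19 ynone C7–C≡C–C(=O)CH3, via lithium acetylide 18 (not isolated)
Conditions: n-BuLi, THF, −78 °C; then 17, −78 → 0 °C; aq. NH4Cl
Reagents that add atoms: none
Why: selective deprotonation of the terminal alkyne and acylation of the lithium acetylide by the Weinreb amide, whose chelated tetrahedral adduct prevents over-addition, brings in C1′ and its methyl group.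

Step 12
Reactants: 19 ynone
Product: 20 (S)-propargylic alcohol C7–C≡C–CH(OH)CH3
Conditions: Ru[(S,S)-TsNCH(Ph)CH(Ph)NH](p-cymene) (2 mol%), i-PrOH, rt
Reagents that add atoms: none
Why: Noyori asymmetric transfer hydrogenation of an alkynyl methyl ketone, in which the (S,S)-configured ruthenium hydride should give the (S)-carbinol at C1′ under catalyst control, while the base-free medium avoids isomerisation of the ynone through the acidic C7–H.

Step 13
Reactants: 20 (S)-propargylic alcohol
Product: 21 arabinose-derived 1,7-enyne (C4 R benzyl ether; C5 S and C6 R cis-acetonide; C7 S isopropenyl; C1′ S tert-butyldimethylsilyl ether)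
Conditions: TBSCl, imidazole, DMF, rt
Reagents that add atoms: tert-butyl(chloro)dimethylsilane, CC(C)(C)[Si](C)(C)Cl
Why: standard silylation masks the propargylic hydroxyl for the cyclisation and the dissolving-metal step.

Step 14
Reactants: 21 1,7-enyne
Product: 23 tricyclic hydrindenone (C1=C7a enone; C3a R; C4 R benzyl ether; C5/C6 acetonide; C7 S isopropenyl; C1′ S silyl ether), via hexacarbonyldicobalt alkyne complex 22 (not isolated)
Conditions: Co2(CO)8 (1.1 equiv), CH2Cl2, rt; then Me3NO (excess), 4 Å MS, CH2Cl2, −10 °C → rt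
Reagents that add atoms: dicobalt octacarbonyl Co2(CO)8 (donor of the C2 carbonyl), [Co].[Co].[C-]#[O+].[C-]#[O+].[C-]#[O+].[C-]#[O+].[C-]#[O+].[C-]#[O+].[C-]#[O+].[C-]#[O+]
Why: Pauson–Khand (2+2+1) cyclocarbonylation: the internal alkyne is bound as its Co2(CO)6 complex, the amine N-oxide removes a CO ligand as CO2, the vinyl group coordinates and inserts into the Co–C7a bond, CO inserts and reductive elimination releases the enone. The closest known reaction type is the N-oxide-promoted intramolecular Pauson–Khand reaction of oxygenated, sugar- or tartrate-derived 1,7-enynes to bicyclo[4.3.0]nonenones. Ring B closes by 6-exo insertion of the terminal alkene (C3a–C7a bond, C3 left outside ring B); ring A then closes by carbonyl insertion and reductive elimination (C3–C2 and C2–C1), and the internal alkyne places the silyloxyethyl arm on the α-carbon C1. The only new stereocentre, C3a, is controlled by the chair-like fold of the C4–C7 tether held by the cis-fused acetonide: C7-isopropenyl and O6 equatorial, O5 and the small benzyloxy group axial, so that C3a should form with its hydrogen syn to O5. The step needs this facial selectivity and chemoselectivity for the vinyl group; the acetonide secures the first and also bends the tether against the usual reluctance of 1,7-enynes, and the second is certain because isopropenyl and alkyne form only a 1,4-enyne, which cannot cyclocarbonylate.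

Step 15
Reactants: 23 tricyclic hydrindenone
Product: 25 trans-fused hydrindan-2-one with free axial C4 hydroxyl (H7a anti to H3a; C1 side chain trans to C7; acetonide and silyl ether kept), via lithium enolate 24 (not isolated)
Conditions: Li (excess), NH3(l)/THF, −78 °C; isoprene; then solid NH4Cl
Reagents that add atoms: none
Why: dissolving-metal (Birch-type) enone reduction, in which the β-carbanion at C7a should be protonated axially to the trans-fused hydrindane, the enolate protects C2 from over-reduction and the benzyl ether is cleaved in the same pot; C1 is set on protonation and equilibration as the thermodynamic epimer.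

Step 16
Reactants: 25 hydroxy ketone
Product: 26 C2 ethylene ketal (spiro-1,3-dioxolane at C2; C4 hydroxyl free)
Conditions: 2,2-dimethyl-1,3-dioxolane (solvent), p-TsOH·H2O (cat.), 40 °C, acetone removed in a N2 stream
Reagents that add atoms: 2,2-dimethyl-1,3-dioxolane, CC1(C)OCCO1
Why: acid-catalysed exchange dioxolanation masks the only ketone so that the C4 carbonyl can later be methylenated alone; the acetone-derived reagent keeps the C5/C6 acetonide in place by mass action, and any C1 epimer equilibrates through the enol before the ketal closes.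

Step 17
Reactants: 26 ketal alcohol
Product: 27 C4 ketone (C2 ketal; acetonide; C1′ silyl ether)
Conditions: Dess–Martin periodinane, pyridine, CH2Cl2, 0 °C → rt
Reagents that add atoms: none
Why: Dess–Martin oxidation of the axial secondary alcohol under buffered, non-enolising conditions should give the ketone without epimerising C3a or C5.

Step 18
Reactants: 27 C4 ketone
Product: 28 C4 exocyclic methylene compound (C2 ketal; acetonide; C1′ silyl ether)
Conditions: Cp2TiMe2, toluene, 65 °C, dark
Reagents that add atoms: dimethyltitanocene Cp2TiMe2, [CH3-].[CH3-].[Ti+4].[cH-]1cccc1.[cH-]1cccc1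
Why: Petasis methylenation, whose non-basic titanium methylidene converts the enolisable α-oxygenated ketone into the alkene without epimerisation at C3a or β-elimination of O6.

Step 19
Reactants: 28 silyl ether
Product: 29 C1′ alcohol (C2 ketal; C4 methylene; acetonide)
Conditions: TBAF, THF, rt → 40 °C
Reagents that add atoms: none
Why: fluoride removes the C1′ silyl group while C2 is still a ketal, so that no β-hydroxy ketone is exposed to base.

Step 20
Reactants: 29 C1′ alcohol
Product: 30 C1′ acetate (C2 ketal; C4 methylene; acetonide)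
Conditions: Ac2O, pyridine, DMAP (cat.), CH2Cl2, rt
Reagents that add atoms: acetic anhydride, CC(=O)OC(C)=O
Why: standard acetylation of the secondary alcohol, with C2 masked so that no β-elimination is possible.

Step 21
Reactants: 30 ketal acetate
Product: 31 cis-5,6-diol with C2 ketone (C4 methylene; C7 isopropenyl; C1′ acetate)
Conditions: AcOH/H2O (4:1), 50 °C
Reagents that add atoms: water, O
Why: mild aqueous acid hydrolyses the C2 dioxolane and the acetonide in one operation, while the acetate and the two 1,1-disubstituted alkenes survive and C1 stays in its thermodynamic configuration.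

Step 22
Reactants: 31 diol
Product: 32 C6 triethylsilyl ether with free axial C5 hydroxyl
Conditions: TESCl (1.1 equiv), imidazole, CH2Cl2, −20 → 0 °C
Reagents that add atoms: chlorotriethylsilane, CC[Si](Cl)(CC)CC
Why: regioselective silylation of a cis-cyclohexanediol at the equatorial hydroxyl (C6) over the axial one (C5), a temporary mask that leaves O5 for esterification.

Step 23
Reactants: 33 (S)-2-acetoxypropanoyl chloride
Product: 34 (S)-3-acetoxybutan-2-one
Conditions: MeLi, CuI, Et2O, 0 °C; then 33, −78 °C
Reagents that add atoms: methyllithium (used as Me2CuLi), [Li]C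
Why: acyl substitution of the acid chloride by the Gilman cuprate stops at the methyl ketone at −78 °C and leaves the acetate and the α-stereocentre untouched.

Step 24
Reactants: 34 (S)-3-acetoxybutan-2-one; 35 tert-butyl 2-(triphenylphosphoranylidene)acetate
Product: 36 tert-butyl (2E,4S)-4-acetoxy-3-methylpent-2-enoate
Conditions: toluene, 90 °C
Reagents that add atoms: none
Why: Wittig olefination of the activated α-acyloxy ketone with a stabilised ylide under neutral conditions should give mainly the E-enoate (ester trans to the branched carbon) without racemisation; a minor Z-isomer would be removed by chromatography.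

Step 25
Reactants: 36 tert-butyl ester
Product: 37 (2E,4S)-4-acetoxy-3-methylpent-2-enoic acid
Conditions: CF3CO2H, CH2Cl2, 0 °C → rt
Reagents that add atoms: none
Why: acidolysis of the tert-butyl ester with loss of isobutene frees the acid while the acetate stays.

Step 26
Reactants: 37 (2E,4S)-4-acetoxy-3-methylpent-2-enoic acid; 32 C6 silyl ether
Product: 39 C5 (2E,4S)-4-acetoxy-3-methylpent-2-enoate with C6 triethylsilyl ether, via mixed anhydride 38 (not isolated)
Conditions: 2,4,6-Cl3C6H2COCl, Et3N, THF, rt; then 32, DMAP, toluene, rt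
Reagents that add atoms: none
Why: Yamaguchi esterification, in which the hindered axial C5 alcohol attacks the enoyl carbonyl of the mixed anhydride under DMAP catalysis; the E-geometry is the thermodynamic one and should be retained.

Step 27
Reactants: 39 C5 ester silyl ether
Product: 40 C5 ester with free equatorial C6 hydroxyl
Conditions: HF·pyridine, pyridine, THF, 0 °C
Reagents that add atoms: none
Why: buffered acidic fluoride cleaves the labile triethylsilyl ether without acyl migration from O5 to O6 and without touching the esters.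

Step 28
Reactants: 40 homoallylic alcohol
Product: 41 C7 (2S)-2-methyloxiran-2-yl compound with free C6 hydroxyl
Conditions: VO(acac)2 (10 mol%), t-BuOOH (decane), CH2Cl2, 0 °C → rt
Reagents that add atoms: tert-butyl hydroperoxide, CC(C)(C)OO
Why: hydroxyl-directed epoxidation of a homoallylic alcohol by the alkylperoxy vanadate of O6 through a chair-like transition state in which the alkene CH2 eclipses C7–H and oxygen reaches the face turned toward O6, which should set the (S)-oxirane carbon; the equatorial O6 is antiperiplanar to C4 and cannot reach the exocyclic methylene, and the enoate is electron-poor.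

Step 29
Reactants: 41 epoxy alcohol; 42 (R)-2-methylbutanoic acid
Product: 43 CNP0170703.2, (1S,3aR,5S,6R,7S,7aR)-1-[(1S)-1-acetoxyethyl]-4-methylidene-6-{[(2R)-2-methylbutanoyl]oxy}-7-[(2S)-2-methyloxiran-2-yl]-2-oxooctahydro-1H-inden-5-yl (2E,4S)-4-acetoxy-3-methylpent-2-enoate
Conditions: DCC, DMAP (cat.), CH2Cl2, 0 °C → rt
Reagents that add atoms: none
Why: Steglich esterification of the equatorial C6 alcohol with the enantiopure acid under nearly neutral conditions, which should spare the epoxide and the β-acetoxy ketone and not racemise the α-stereocentre.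

Compound list
1 | D-arabinose | O=C[C@@H](O)[C@H](O)[C@H](O)CO | starting material
2 | 3,4-O-isopropylidene-D-arabinopyranose (anomeric mixture) | OC1[C@@H](O)[C@@H]2OC(C)(C)O[C@@H]2CO1 | intermediate
3 | 1,2-dideoxy-4,5-O-isopropylidene-D-arabino-hex-1-enitol | C=C[C@@H](O)[C@@H]1OC(C)(C)O[C@@H]1CO | intermediate
4 | 6-O-(tert-butyldiphenylsilyl)-1,2-dideoxy-4,5-O-isopropylidene-D-arabino-hex-1-enitol | C=C[C@@H](O)[C@@H]1OC(C)(C)O[C@@H]1CO[Si](c1ccccc1)(c1ccccc1)C(C)(C)C | intermediate
5 | 3-O-benzyl-6-O-(tert-butyldiphenylsilyl)-1,2-dideoxy-4,5-O-isopropylidene-D-arabino-hex-1-enitol | C=C[C@@H](OCc1ccccc1)[C@@H]2OC(C)(C)O[C@@H]2CO[Si](c1ccccc1)(c1ccccc1)C(C)(C)C | intermediate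
6 | 3-O-benzyl-1,2-dideoxy-4,5-O-isopropylidene-D-arabino-hex-1-enitol | C=C[C@@H](OCc1ccccc1)[C@@H]2OC(C)(C)O[C@@H]2CO | intermediate
7 | ethyl 2-(triphenylphosphoranylidene)propanoate | CCOC(=O)C(C)=P(c1ccccc1)(c1ccccc1)c1ccccc1 | starting material
8 | aldehyde of 6 (formyl group = C7; not isolated) | C=C[C@@H](OCc1ccccc1)[C@@H]2OC(C)(C)O[C@@H]2C=O | intermediate
9 | ethyl (E)-enoate (C7=C(CH3)CO2Et on C6; C4 benzyl ether; C5/C6 acetonide) | C=C[C@@H](OCc1ccccc1)[C@@H]2OC(C)(C)O[C@@H]2/C=C(\C)C(=O)OCC | intermediate
10 | (E)-allylic alcohol from 9 | C=C[C@@H](OCc1ccccc1)[C@@H]2OC(C)(C)O[C@@H]2/C=C(\C)CO | intermediate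
11 | triethyl orthoacetate | CCOC(C)(OCC)OCC | starting material
12 | ketene acetal of 10 (not isolated) | C=C[C@@H](OCc1ccccc1)[C@@H]2OC(C)(C)O[C@@H]2/C=C(\C)COC(=C)OCC | intermediate
13 | ethyl ester with C7 isopropenyl and CH2CO2Et arm | C=C[C@@H](OCc1ccccc1)[C@@H]2OC(C)(C)O[C@@H]2[C@@H](C(C)=C)CC(=O)OCC | intermediate
14 | aldehyde C7–CH2–CHO | C=C[C@@H](OCc1ccccc1)[C@@H]2OC(C)(C)O[C@@H]2[C@@H](C(C)=C)CC=O | intermediate
15 | alkenyl nonaflate of 14 (E/Z; not isolated) | C=C[C@@H](OCc1ccccc1)[C@@H]2OC(C)(C)O[C@@H]2[C@@H](C(C)=C)C=COS(=O)(=O)C(F)(F)C(F)(F)C(F)(F)C(F)(F)F | intermediate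
16 | terminal alkyne C7–C≡CH | C=C[C@@H](OCc1ccccc1)[C@@H]2OC(C)(C)O[C@@H]2[C@@H](C(C)=C)C#C | intermediate
17 | N-methoxy-N-methylacetamide | CC(=O)N(C)OC | starting material
18 | lithium acetylide of 16 (not isolated) | C=C[C@@H](OCc1ccccc1)[C@@H]2OC(C)(C)O[C@@H]2[C@@H](C(C)=C)C#C[Li] | intermediate
19 | ynone C7–C≡C–C(=O)CH3 | C=C[C@@H](OCc1ccccc1)[C@@H]2OC(C)(C)O[C@@H]2[C@@H](C(C)=C)C#CC(C)=O | intermediate
20 | (S)-propargylic alcohol | C=C[C@@H](OCc1ccccc1)[C@@H]2OC(C)(C)O[C@@H]2[C@@H](C(C)=C)C#C[C@@H](O)C | intermediate
21 | 1,7-enyne, key-step precursor (C4 benzyl ether; C5/C6 acetonide; C7 isopropenyl; C1′ TBS ether) | C=C[C@@H](OCc1ccccc1)[C@@H]2OC(C)(C)O[C@@H]2[C@@H](C(C)=C)C#C[C@@H](O[Si](C)(C)C(C)(C)C)C | intermediate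
22 | hexacarbonyldicobalt complex of the alkyne of 21 (not isolated) | C=C[C@@H](OCc1ccccc1)[C@@H]2OC(C)(C)O[C@@H]2[C@@H](C(C)=C)C34[Co]5(=C=O)(=C=O)(=C=O)[Co]3(=C=O)(=C=O)(=C=O)C45[C@@H](O[Si](C)(C)C(C)(C)C)C | intermediate
23 | tricyclic hydrindenone, key-step product (C1=C7a enone) | c1ccccc1CO[C@@H]2[C@@H]3CC(=O)C([C@H](C)O[Si](C)(C)C(C)(C)C)=C3[C@H](C(C)=C)[C@H]4OC(C)(C)O[C@H]42 | intermediate
24 | lithium C1=C2 enolate and C4 alkoxide (not isolated) | [Li]O[C@@H]2[C@@H]3CC(O[Li])=C([C@H](C)O[Si](C)(C)C(C)(C)C)[C@H]3[C@H](C(C)=C)[C@H]4OC(C)(C)O[C@H]42 | intermediate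
25 | trans-hydrindan-2-one with C4 hydroxyl | O[C@@H]2[C@@H]3CC(=O)[C@H]([C@H](C)O[Si](C)(C)C(C)(C)C)[C@H]3[C@H](C(C)=C)[C@H]4OC(C)(C)O[C@H]42 | intermediate
26 | C2 ethylene ketal with C4 hydroxyl | O[C@@H]2[C@@H]3CC5(OCCO5)[C@H]([C@H](C)O[Si](C)(C)C(C)(C)C)[C@H]3[C@H](C(C)=C)[C@H]4OC(C)(C)O[C@H]42 | intermediate
27 | C4 ketone (C2 ketal) | O=C2[C@@H]3CC5(OCCO5)[C@H]([C@H](C)O[Si](C)(C)C(C)(C)C)[C@H]3[C@H](C(C)=C)[C@H]4OC(C)(C)O[C@H]42 | intermediate
28 | C4 methylene compound (C2 ketal; C1′ TBS ether) | C=C2[C@@H]3CC5(OCCO5)[C@H]([C@H](C)O[Si](C)(C)C(C)(C)C)[C@H]3[C@H](C(C)=C)[C@H]4OC(C)(C)O[C@H]42 | intermediate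
29 | C1′ alcohol (C2 ketal) | C=C2[C@@H]3CC5(OCCO5)[C@H]([C@H](C)O)[C@H]3[C@H](C(C)=C)[C@H]4OC(C)(C)O[C@H]42 | intermediate
30 | C1′ acetate (C2 ketal) | C=C2[C@@H]3CC5(OCCO5)[C@H]([C@H](C)OC(C)=O)[C@H]3[C@H](C(C)=C)[C@H]4OC(C)(C)O[C@H]42 | intermediate
31 | cis-5,6-diol with C2 ketone | C=C2[C@@H]3CC(=O)[C@H]([C@H](C)OC(C)=O)[C@H]3[C@H](C(C)=C)[C@@H](O)[C@H]2O | intermediate
32 | C6 triethylsilyl ether, C5 alcohol | C=C2[C@@H]3CC(=O)[C@H]([C@H](C)OC(C)=O)[C@H]3[C@H](C(C)=C)[C@@H](O[Si](CC)(CC)CC)[C@H]2O | intermediate
33 | (S)-2-acetoxypropanoyl chloride | C[C@H](OC(C)=O)C(Cl)=O | starting material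
34 | (S)-3-acetoxybutan-2-one | C[C@H](OC(C)=O)C(C)=O | intermediate
35 | tert-butyl 2-(triphenylphosphoranylidene)acetate | CC(C)(C)OC(=O)C=P(c1ccccc1)(c1ccccc1)c1ccccc1 | starting material
36 | tert-butyl (2E,4S)-4-acetoxy-3-methylpent-2-enoate | C[C@H](OC(C)=O)/C(C)=C/C(=O)OC(C)(C)C | intermediate
37 | (2E,4S)-4-acetoxy-3-methylpent-2-enoic acid | C[C@H](OC(C)=O)/C(C)=C/C(=O)O | intermediate
38 | mixed anhydride of 37 with 2,4,6-trichlorobenzoic acid (not isolated) | C[C@H](OC(C)=O)/C(C)=C/C(=O)OC(=O)c1c(Cl)cc(Cl)cc1Cl | intermediate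
39 | C5 pentenoate, C6 triethylsilyl ether | C=C2[C@@H]3CC(=O)[C@H]([C@H](C)OC(C)=O)[C@H]3[C@H](C(C)=C)[C@@H](O[Si](CC)(CC)CC)[C@H]2OC(=O)/C=C(\C)[C@H](C)OC(C)=O | intermediate
40 | C5 pentenoate, C6 alcohol | C=C2[C@@H]3CC(=O)[C@H]([C@H](C)OC(C)=O)[C@H]3[C@H](C(C)=C)[C@@H](O)[C@H]2OC(=O)/C=C(\C)[C@H](C)OC(C)=O | intermediate
41 | C7 (2S)-2-methyloxiranyl compound, C6 alcohol | C=C2[C@@H]3CC(=O)[C@H]([C@H](C)OC(C)=O)[C@H]3[C@H]([C@@]4(C)CO4)[C@@H](O)[C@H]2OC(=O)/C=C(\C)[C@H](C)OC(C)=O | intermediate
42 | (R)-2-methylbutanoic acid | CC[C@@H](C)C(O)=O | starting material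
43 | CNP0170703.2 | C=C1[C@@H]2CC(=O)[C@H]([C@H](C)OC(C)=O)[C@H]2[C@H]([C@@]2(C)CO2)[C@@H](OC(=O)[C@H](C)CC)[C@H]1OC(=O)/C=C(\C)[C@H](C)OC(C)=O | target

Total step count: 29. Longest linear sequence: 26 steps (steps 1–22 and 26–29); steps 23–25 make the side-chain acid.

Steps most likely to fail

Step 14. The hexacarbonyldicobalt complex of the doubly branched internal alkyne may fail to take up the vinyl group, so that the slow 1,7-closure loses to decomplexation, or it may close with little facial bias at C3a. The fallback is the isocyanide version of the (2+2+1) reaction at a single metal centre. It sets out from 21: zerovalent nickel [Ni(cod)2, PBu3] and 2,6-dimethylphenyl isocyanide in DMF at 50 °C should form a nickelacyclopentene, insert the isocyanide and release the N-(2,6-dimethylphenyl) iminocyclopentene F1. Hydrolysis of the imine with aqueous oxalic acid in THF comes back to the route at 23.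

Step 8. The cis substituent on the dioxolane crowds the face anti to O6, so the facial selectivity of the sigmatropic shift may be poor or reversed at C7. The fallback sets C7 by conjugate addition, in which the isopropenyl group and not the two-carbon arm is the entering group, so that the opposite, less crowded face of the same alkene leads to the same configuration. It sets out from 6: Dess–Martin oxidation to aldehyde 8 and Ando-type Z-selective olefination [ethyl 2-(diphenoxyphosphoryl)acetate, NaH, THF, −78 °C] should give the ethyl (Z)-enoate F2. Lithium diisopropenylcuprate with BF3·OEt2 in THF at −78 °C, a reagent type that adds to Z-configured γ-alkoxy enoates to give syn adducts, then leads to 13, where the route is rejoined.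

Step 28. Oxygen delivery from O6 may reach the wrong face of the isopropenyl group if the reacting rotamer is not the one with CH2 eclipsing C7–H, which would give the epimeric oxirane. The fallback replaces substrate control by reagent control. It sets out from 40 and comes back at 41: a chiral bis-hydroxamic acid vanadium catalyst [VO(Oi-Pr)3 with a C2-symmetric bis-hydroxamic acid ligand, cumene hydroperoxide, toluene, rt], a system known for the asymmetric epoxidation of homoallylic alcohols, is used with the ligand antipode that delivers oxygen to the required face; no new compound is made (F0).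

Further compounds
F1 | step 14 | N-(2,6-dimethylphenyl) imine of hydrindenone 23 | c1ccccc1CO[C@@H]2[C@@H]3CC(=Nc5c(C)cccc5C)C([C@H](C)O[Si](C)(C)C(C)(C)C)=C3[C@H](C(C)=C)[C@H]4OC(C)(C)O[C@H]42
F2 | step 8 | ethyl (Z)-enoate C6–C7H=CH–CO2Et (C4 benzyl ether; C5/C6 acetonide) | C=C[C@@H](OCc1ccccc1)[C@@H]2OC(C)(C)O[C@@H]2/C=C\C(=O)OCC
F0 | step 28 | none | none
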